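## Retrosynthetic overview

1. Deoxycaespitol is opened at both rings at once (C1–C6 of the cyclohexane, O–C7 of the oxane) to an acyclic (6E)-C15 chain carrying a 2-bromo-3-chloro unit, a C1 leaving group and a 10-bromo-11-ol.
2. Forward ring order, in one operation: cyclohexane first (the 6,7-alkene opens a C1/C2 bromonium ion at C1), then the oxane (the C11 hydroxyl traps the C7 cation).
3. The C2–Br/C3–Cl pair comes from enantioselective anti bromochlorination of a (2Z)-allylic alcohol; C10–Br comes from bromide opening (inversion) of a (10R)-epoxide.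
4. The (2Z,6E) skeleton comes from Z-selective alkylation of dilithiated prenol with (R)-6,7-epoxygeranyl chloride, made by Shi epoxidation of geranyl chloride.

Assumption: farnesane numbering (C1 = CH2O carbon) is used for positions in all intermediates, and in step 4 the ligand enantiomer that gives the 2R,3R product is taken.

## Route

Step 1
Reactants: 1 geranyl chloride [(2E)-1-chloro-3,7-dimethylocta-2,6-diene]
Product: 2 (R)-6,7-epoxygeranyl chloride [(3R)-3-[(3E)-5-chloro-3-methylpent-3-en-1-yl]-2,2-dimethyloxirane]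
Conditions: D-fructose-derived Shi ketone (30 mol%), KHSO5 (as Oxone), K2CO3, Bu4NHSO4, MeCN/dimethoxymethane/aq. Na2B4O7 buffer (pH 10.5), 0 °C, 2 h
Reagents that add atoms: potassium peroxymonosulfate KHSO5, [K+].[O-]S(=O)(=O)OO
Why: Shi asymmetric epoxidation (chiral dioxirane, spiro transition state): the electron-rich 6,7-alkene reacts in preference to the chloride-deactivated 2,3-alkene, and the D-fructose-derived ketone delivers oxygen to the face that gives the R epoxide.

Step 2
Reactants: 3 prenol (3-methylbut-2-en-1-ol); 2 (R)-6,7-epoxygeranyl chloride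
Product: 5 (2Z,6E)-9-[(2R)-3,3-dimethyloxiran-2-yl]-3,7-dimethylnona-2,6-dien-1-ol, via dilithiated prenol 4 (not isolated)
Conditions: n-BuLi (2.1 equiv), TMEDA, Et2O/hexane, 0 °C to rt, 20 h; then 2 (0.75 equiv), THF, −78 to 0 °C; H2O quench
Reagents that add atoms: none
Why: Alkoxide-directed allylic lithiation removes a proton from the methyl cis to CH2OLi, and SN2 alkylation of the chelated Z-allyllithium at its CH2 terminus by the primary allylic chloride places the new chain cis to CH2OH (2Z), leaving the 6E alkene and the epoxide centre untouched.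

Step 3
Reactants: 5 (2Z,6E)-9-[(2R)-3,3-dimethyloxiran-2-yl]-3,7-dimethylnona-2,6-dien-1-ol
Product: 6 (2Z,6E,10S)-10-bromo-3,7,11-trimethyldodeca-2,6-diene-1,11-diol
Conditions: Li2NiBr4 (from 2 LiBr + NiBr2, 2 equiv), THF, 0 °C to rt; pH 7 buffer
Reagents that add atoms: dilithium tetrabromonickelate Li2NiBr4, [Li+].[Li+].[Ni+2].[Br-].[Br-].[Br-].[Br-]
Why: Regioselective SN2 epoxide opening: bromide attacks the less hindered secondary C10 with inversion (10R epoxide to 10S bromide), and the tertiary C11–O bond stays as the hydroxyl.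

Step 4
Reactants: 6 (2Z,6E,10S)-10-bromo-3,7,11-trimethyldodeca-2,6-diene-1,11-diol
Product: 7 (2R,3R,6E,10S)-2,10-dibromo-3-chloro-3,7,11-trimethyldodec-6-ene-1,11-diol
Conditions: NBS (1.05 equiv), ClTi(OiPr)3 (2.2 equiv), chiral O,N,O Schiff-base ligand (amino-alcohol salicylaldimine, 20 mol%), hexanes, −20 °C
Reagents that add atoms: N-bromosuccinimide, O=C1CCC(=O)N1Br; chlorotitanium triisopropoxide ClTi(OiPr)3, CC(C)O[Ti](Cl)(OC(C)C)OC(C)C
Why: Catalytic enantioselective bromochlorination of an allylic alcohol under titanium alkoxide/Schiff-base control: the bound allylic hydroxyl confines the reaction to the 2,3-alkene, anti addition across the Z alkene puts Br at C2 and titanium-delivered chloride at the tertiary C3, and the ligand enantiomer fixes the face to give 2R,3R.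

Step 5
Reactants: 7 (2R,3R,6E,10S)-2,10-dibromo-3-chloro-3,7,11-trimethyldodec-6-ene-1,11-diol
Product: 11 deoxycaespitol [(3S,6R)-3-bromo-6-[(1R,3R,4R)-3-bromo-4-chloro-4-methylcyclohexyl]-2,2,6-trimethyloxane], via primary triflate 8 (not isolated), via bromonium ion 9 (not isolated), via tertiary carbocation 10 (not isolated)
Conditions: Tf2O (1.05 equiv), 2,6-di-tert-butyl-4-methylpyridine (3 equiv), CH2Cl2, −78 °C, 20 min; then dilute with CH2Cl2/(CF3)2CHOH (3:1, to 0.005 M), −30 to 0 °C
Reagents that add atoms: none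
Why: Proposed new method: the β-bromo primary triflate ionises with anchimeric assistance to a configurationally defined C1/C2 bromonium ion, the 6E trisubstituted alkene opens it at the unhindered primary C1 through a chair in which the anti-periplanar bridging bromine must end up equatorial at C2 (so Cl and the C6 side chain are equatorial and the C3 methyl axial, giving 6R), and the resulting C7 cation is trapped by the C11 hydroxyl through a second chair with equatorial Br and cyclohexyl (7R, consistent with anti addition across the 6E alkene); the closest known reaction types are solvolytic cation-olefin cyclisation of alkenyl sulfonates, stereospecific bromonium generation from β-bromo sulfonates in (CF3)2CHOH, distal opening of halonium ions that carry an α-haloalkyl group, and oxacyclisation of a tertiary alcohol onto a tertiary cation.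

## Compound list

1 | geranyl chloride, (2E)-1-chloro-3,7-dimethylocta-2,6-diene | ClC/C=C(\C)CCC=C(C)C | starting material
2 | (R)-6,7-epoxygeranyl chloride, (3R)-3-[(3E)-5-chloro-3-methylpent-3-en-1-yl]-2,2-dimethyloxirane | ClC/C=C(\C)CC[C@H]1OC1(C)C | intermediate
3 | prenol, 3-methylbut-2-en-1-ol | CC(C)=CCO | starting material
4 | dilithiated prenol, lithium (2Z)-4-lithio-3-methylbut-2-en-1-olate | [Li]C/C(C)=C\CO[Li] | intermediate
5 | (2Z,6E)-9-[(2R)-3,3-dimethyloxiran-2-yl]-3,7-dimethylnona-2,6-dien-1-ol | OC/C=C(/C)CC/C=C(\C)CC[C@H]1OC1(C)C | intermediate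
6 | (2Z,6E,10S)-10-bromo-3,7,11-trimethyldodeca-2,6-diene-1,11-diol | OC/C=C(/C)CC/C=C(\C)CC[C@H](Br)C(C)(C)O | intermediate
7 | (2R,3R,6E,10S)-2,10-dibromo-3-chloro-3,7,11-trimethyldodec-6-ene-1,11-diol | OC[C@@H](Br)[C@](C)(Cl)CC/C=C(\C)CC[C@H](Br)C(C)(C)O | intermediate
8 | primary triflate, (2R,3R,6E,10S)-2,10-dibromo-3-chloro-11-hydroxy-3,7,11-trimethyldodec-6-en-1-yl trifluoromethanesulfonate | FC(F)(F)S(=O)(=O)OC[C@@H](Br)[C@](C)(Cl)CC/C=C(\C)CC[C@H](Br)C(C)(C)O | intermediate
9 | bromonium ion bridging C1 and C2 of 8 (C2, C3 and C10 arranged as in 7), triflate salt | C1[Br+][C@H]1[C@](C)(Cl)CC/C=C(\C)CC[C@H](Br)C(C)(C)O.[O-]S(=O)(=O)C(F)(F)F | intermediate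
10 | tertiary carbocation, (5S)-5-bromo-2-[(1R,3R,4R)-3-bromo-4-chloro-4-methylcyclohexyl]-6-hydroxy-6-methylheptan-2-ylium triflate | C[C+]([C@@H]1CC[C@@](C)(Cl)[C@H](Br)C1)CC[C@H](Br)C(C)(C)O.[O-]S(=O)(=O)C(F)(F)F | intermediate
11 | deoxycaespitol, (3S,6R)-3-bromo-6-[(1R,3R,4R)-3-bromo-4-chloro-4-methylcyclohexyl]-2,2,6-trimethyloxane | CC1(C)O[C@@](C)([C@@H]2CC[C@@](C)(Cl)[C@H](Br)C2)CC[C@@H]1Br | target

## Step count and risks

Total step count: 5.
Longest linear sequence: 5 steps (1 → 2 → 5 → 6 → 7 → 11).

Steps most likely to fail: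

**Step 5 (bicyclisation).** The alkene may attack C2 of the bromonium ion to give a cyclopentane, or the triflate may simply solvolyse. The fallback sets out from diol 6 and reverses the order of events. The (2Z)-allylic alcohol is ionised (Bi(OTf)3, 5 mol%, CH2Cl2/(CF3)2CHOH, −30 °C), the neryl-type allyl cation is attacked by the 6E alkene, and the C7 cation is trapped by the C11 hydroxyl. C10 controls C7 through the oxane chair and anti addition across the 6E alkene sets C6. This gives (3S,6R)-3-bromo-2,2,6-trimethyl-6-[(1R)-4-methylcyclohex-3-en-1-yl]oxane F1. BrCl is then added across the ring alkene under kinetic conditions (NBS, Et4NCl, CH2Cl2, −78 °C). Because the side chain locks the ring, the trans-diaxial diastereomer is expected to be the main product, so 11 is a minor component that must be separated; the route is rejoined at 11.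

**Step 4 (bromochlorination).** The free C11 hydroxyl may be bromoetherified onto the 6,7-alkene by NBS, and a Z-trisubstituted substrate may give lower selectivity. The fallback sets out from epoxy alcohol 5, where the tertiary oxygen is still masked in the epoxide. The same titanium/Schiff-base bromochlorination is run on 5 to give (2R,3R,6E)-2-bromo-3-chloro-9-[(2R)-3,3-dimethyloxiran-2-yl]-3,7-dimethylnon-6-en-1-ol F2. The epoxide is then opened with Li2NiBr4 as in step 3, and the route is rejoined at 7.

**Step 2 (dianion alkylation).** Terminal versus internal attack of the allyllithium, loss of Z geometry, or attack on the epoxide may lower the yield. The fallback sets out from chloride 2 and builds the Z alkene by syn carbocupration: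
- Alkylation of 2 with LiCH2C≡CSiMe3 (from 1-trimethylsilylpropyne and n-BuLi, THF, −78 °C) gives trimethyl[(5E)-8-[(2R)-3,3-dimethyloxiran-2-yl]-6-methyloct-5-en-1-yn-1-yl]silane F3.
- MeLi·LiBr followed by ClCO2Me gives methyl (6E)-9-[(2R)-3,3-dimethyloxiran-2-yl]-7-methylnon-6-en-2-ynoate F4.
- Me2CuLi in THF at −78 °C adds methyl and copper syn across the alkyne and, after protonation, gives methyl (2Z,6E)-9-[(2R)-3,3-dimethyloxiran-2-yl]-3,7-dimethylnona-2,6-dienoate F5.
- i-Bu2AlH at −78 °C reduces the ester, and the route is rejoined at 5.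

Further compounds
F1 | step 5 | (3S,6R)-3-bromo-2,2,6-trimethyl-6-[(1R)-4-methylcyclohex-3-en-1-yl]oxane | CC1(C)O[C@@](C)([C@@H]2CCC(C)=CC2)CC[C@@H]1Br
F2 | step 4 | (2R,3R,6E)-2-bromo-3-chloro-9-[(2R)-3,3-dimethyloxiran-2-yl]-3,7-dimethylnon-6-en-1-ol | OC[C@@H](Br)[C@](C)(Cl)CC/C=C(\C)CC[C@H]1OC1(C)C
F3 | step 2 | trimethyl[(5E)-8-[(2R)-3,3-dimethyloxiran-2-yl]-6-methyloct-5-en-1-yn-1-yl]silane | C[Si](C)(C)C#CCC/C=C(\C)CC[C@H]1OC1(C)C
F4 | step 2 | methyl (6E)-9-[(2R)-3,3-dimethyloxiran-2-yl]-7-methylnon-6-en-2-ynoate | COC(=O)C#CCC/C=C(\C)CC[C@H]1OC1(C)C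
F5 | step 2 | methyl (2Z,6E)-9-[(2R)-3,3-dimethyloxiran-2-yl]-3,7-dimethylnona-2,6-dienoate | COC(=O)/C=C(/C)CC/C=C(\C)CC[C@H]1OC1(C)C
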